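Temperature is what separates these flasks. J dissolves to L and Q feeds X; L then takes X to L.X, takes E to L.E, or takes L.X on to L.L.X.

| setting | Saturday's | Tuesday's | Sunday's |
|---|---|---|---|
| J | 0.51 M | 0.51 M | 0.51 M |
| E | 1.05 equiv | 1.05 equiv | 1.05 equiv |
| Q | 34 mM (held) | 34 mM (held) | 34 mM (held) |
| temperature | 45 °C |  | 60 °C |
| time | 8.0 h | 8.0 h | 8.0 h |
| remark |  | at 60 °C until 4.0 h, from then on at 45 °C |  |

1. the flask that comes out highest in amount of L.X, in percent of the J charged, or "all alike" when all lie within 1.5 percentage points (Saturday's / Tuesday's / Sunday's / all alike)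
2. L.X at the end, in percent of the J charged, Saturday's
3. L.X at the end, in percent of the J charged, Tuesday's
4. L.X at the end, in percent of the J charged, Sunday's

- percent here means J units held: one L.L.X counts as two
- J is a solid; its amount is given per volume of the solution
- at the start none of X is dissolved
- at 60 °C the constants are as listed, elsewhere as the activation energies make them
- at the start none of J is in solution
- what has only dissolved of J counts as not reacted

Here is what looks wrong: going from 60 °C to 45 °C slows the making of L.X 2.8 times, yet I expect the cooler flask to keep more L.X.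

1. I turn the two first steps of L into rates per minute at the charged amounts, with X at saturation and E at 0.536 M. I call their ratio, the rate of L toward X over the rate of L toward E, the split, a selectivity factor. At 60 °C it is 1.21, so 45.3% of L goes to E.

2. Cooling slows the loss to E 3.6 times, harder than it slows the step to L.X. The split therefore rises to 1.56 at 45 °C, and the share lost falls to 39.0%. The step to L.L.X also slows harder, 3.2 times.

3. Does the cool flask have the time? J dissolves in 152 min at its initial rate, and L lasts 127 min at 45 °C. Together these are shorter than the 8.0 h allowed.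

4. At 60 °C, L lasts 40.2 min with X at saturation and E at its charge, and this time added to the dissolving time is shorter than the 4.0 h before the change; but that only compares times and doesn't say that L is gone by then. I score Tuesday's at the hot split, and the highest split goes to Saturday's. My reckoning gives a ranking, not percentages of L.X.

The forecast names Saturday's: 26.3% (23.5% to 29%) for Saturday's, 22.7% (20% to 25.5%) for Tuesday's and 21.5% (19% to 24%) for Sunday's. Its ground is that “the cooler flask keeps more selectivity”.

    L + X → L.X (k1 = 0.40 M⁻¹ min⁻¹, Ea1 = 61.0 kJ mol⁻¹)
    L + E → L.E (k2 = 0.021 M⁻¹ min⁻¹, Ea2 = 76.0 kJ mol⁻¹)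
    Q ⇌ X, rate k3*(csat - [X]) (k3 = 0.043 min⁻¹, csat = 34 mM)
    L + L.X → L.L.X (k4 = 0.054 M⁻¹ min⁻¹, Ea4 = 68.0 kJ mol⁻¹)
    J ⇌ L, rate k5*(cs5 - [L]) while solid is left; crystals form when [L] > cs5 (cs5 = 0.39 M, k5 = 0.0086 min⁻¹)
    (constants at 60 °C)

The simulation gives 24.9% for Saturday's, 21.0% for Tuesday's and 20.3% for Sunday's, so Saturday's leads, as the forecast said. At 4.00 h, Tuesday's still holds 12.8% as L. Cooling can act on that L, and the two shares differ on it by 0.8 percentage points. Tuesday's ends 0.7 points above Sunday's, less than Saturday's lead over Tuesday's.

A flask like Sunday's but with 0.260 equiv of E has a split of 4.88, so 17.0% should go to E. Computed, it ends with 15.5% as L.E, 21.9% as L.X and 61.9% as L.L.X.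

The constants were set for the occasion.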